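At the first reading, 10.0 min in, the flask read 60.6% of its starting complex and 26.4% as complex with one exchanged.

| setting | autumn | flask |
|---|---|---|
| starting complex | 1.1 M | 1.1 M |
| incoming ligand | 1 equiv | 1.00 equiv |
| remark | the very flask that is asked about, followed so far |  |
| time |  | 8.0 h |

- autumn (time / min: complex with one exchanged / %, starting complex / %): 10.0: 26.4, 60.6; 20.0: 32.2, 44.4; 50.0: 33.9, 28.2; 90.0: 30.8, 21.5

(scatter of a reading: 0.5 percentage points)



- time up to 8.0 h at which complex with one exchanged stands highest
- the amount of complex with one exchanged, in percent of the starting complex charged, at that time
- the first time at which complex with one exchanged reaches 17%, in the same percent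

I took the two partners as charged equally and used one for one, which gives a rate law that integrates in closed form: charge over amount left, less one, equals time over the exchange clock, the time in which the starting complex halves on this law, read from the first reading as 15.4 min.

In one extreme version of the flask nothing left the complex with one exchanged, so I reckoned the mark of 17% at 0.0525 h. In the other, the share of reacted starting complex read as complex with one exchanged at the first reading, 67.0%, held from the start, so more had to react and I reckoned the mark at 0.0871 h. I put the real flask between them, since I took the share to start undiminished and to have come down to the read value by 10.0 min, later than both times, and I committed to the middle, 0.0698 h.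

The forecast gave 0.075 h, a little later than my middle, and a highest point of 34.3% at 0.7 h, adding: “A later, higher rise seems unlikely”.

The flask gave 0.0721 h, and its best was 34.6% at 0.670 h.

    starting complex + incoming ligand → leaving ligand + complex with one exchanged (k = 0.00100 M⁻¹ s⁻¹)
    complex with one exchanged + incoming ligand → leaving ligand + complex with two exchanged (k = 3.90 × 10⁻⁴ M⁻¹ s⁻¹)
    complex with two exchanged + incoming ligand → leaving ligand + complex with three exchanged (k = 1.40 × 10⁻⁴ M⁻¹ s⁻¹)
    complex with one exchanged ⇌ isomer of the product (K = 0.470, k = 0.00230 s⁻¹)
    complex with one exchanged → over-reaction product (k = 1.00 × 10⁻⁴ s⁻¹)

The mark fell inside my window , and the amount stayed near its best from 0.382 h to 1.15 h, a span holding the reading at 50.0 min . Early on, at 0.176 h, complex with one exchanged was made 1.77 times faster than it was used up, each step taken net. At 4.00 h the incoming ligand, the limiting reagent in this flask, stood at 0.232% of its charge, and at 8.00 h complex with one exchanged stood at 6.59% and over-reaction product at 54.0%. For the neighbour flask with 0.44 M of starting complex, at the same equivalents, I scaled the clock to 0.641 h, and that flask's best was 30.3%, lower than this flask's.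

The numbers in the tables were computed with made-up constants; scatter was added.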